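**Plan**
1. Retrosynthesis: after putting nine benzyl ethers on, ring C of the upper unit is opened at O1–C8a; then the C2–aryl (B ring), C4–C8′ (link to catechin) and C3–C4 bonds are cut. This leaves an A-ring salicylaldehyde, a glycolate imide, an aryl bromide and (+)-catechin.
2. Enabling feature: O1 joins an sp2 carbon of ring A (C8a) to the benzylic stereocentre C2. The oxygen can therefore already sit on C2 as an open-chain carbinol, and ring C is closed last at the aryl end by Pd-catalysed C–O coupling, with C2 untouched (threo C2/C3 becomes 2,3-cis).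
3. Forward order: glycolate aldol makes C3–C4; the A-ring phenol is tied into a dihydrocoumarin (a temporary ring with the same six atoms as ring C) whose C4 is arylated by catechin C8; lactone reduction, B-ring Grignard addition at C2, phenol to triflate, ring C closure, debenzylation.
4. Stereochemistry: C3 from the Evans auxiliary; C4 by arene attack on the lactone C4 cation anti to the C3 benzyloxy group (3,4-trans); C2 by chelate-controlled Grignard addition; C2′/C3′ from (+)-catechin; the ring closure creates no stereocentre.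

Key step: step 12

Remark: the upper unit carries flavan numbers (O1, C2, C3, C4, C4a, C5–C8, C8a; B ring on C2) in all lactone and open-chain intermediates, and primed numbers belong to the catechin unit. Arylation at catechin C8 rather than C6 is assumed, as is usual for 5,7-di-O-benzylflavans.

**Route**

Step 1
Reactants: 1 3,5-bis(benzyloxy)phenol
Product: 2 2,4-bis(benzyloxy)-6-hydroxybenzaldehyde
Conditions: MgCl2, Et3N, (CH2O)n, MeCN, reflux
Reagents that add atoms: paraformaldehyde (formaldehyde), C=O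
Why: Magnesium-mediated ortho-formylation of a phenol (Casnati–Skattebøl reaction) delivers formaldehyde within the magnesium phenoxide to the ortho carbon only, and the two ortho positions of 1 are equivalent.

Step 2
Reactants: 2 2,4-bis(benzyloxy)-6-hydroxybenzaldehyde
Product: 3 2,4-bis(benzyloxy)-6-[(tert-butyldimethylsilyl)oxy]benzaldehyde
Conditions: TBSCl, imidazole, DMAP (cat.), DMF, rt
Reagents that add atoms: tert-butyldimethylsilyl chloride, CC(C)(C)[Si](C)(C)Cl
Why: Silylation of the phenol masks the acidic OH for the enolate step and can be undone later by fluoride without acid.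

Step 3
Reactants: 4 (R)-4-benzyloxazolidin-2-one; 5 (benzyloxy)acetyl chloride
Product: 6 (R)-4-benzyl-3-[(benzyloxy)acetyl]oxazolidin-2-one
Conditions: n-BuLi, THF, −78 °C; then 5, −78 → 0 °C
Reagents that add atoms: none
Why: N-Acylation of the lithiated oxazolidinone by the acid chloride is the standard preparation of Evans imides.

Step 4
Reactants: 6 (R)-4-benzyl-3-[(benzyloxy)acetyl]oxazolidin-2-one; 3 silyl-protected aldehyde
Product: 8 (2R,3S) syn-aldol imide, via Z-boron enolate 7 (not isolated)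
Conditions: 6, Bu2BOTf, Et3N, CH2Cl2, −78 → 0 °C; then 3, −78 → 0 °C; pH 7 buffer, MeOH, H2O2, 0 °C
Reagents that add atoms: none
Why: Evans syn-aldol addition, in which the (Z)-dibutylboron enolate 7 reacts through a chair Zimmerman–Traxler transition state on the face opposite the benzyl group of the (R)-auxiliary and so fixes C3 as R; the C4 carbinol configuration does not matter because this centre is ionised in step 8.

Step 5
Reactants: 8 (2R,3S) syn-aldol imide
Product: 10 (3R,4S)-3,5,7-tris(benzyloxy)-4-hydroxychroman-2-one, via free phenol 9 (not isolated)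
Conditions: TBAF, AcOH, THF, 0 °C; then Et3N, DMAP (cat.), rt
Reagents that add atoms: none
Why: Fluoride cleaves the aryl silyl ether and the liberated phenol is acylated intramolecularly by the N-acyloxazolidinone (6-exo-trig lactonisation with loss of the auxiliary), while acetic acid buffering should prevent retro-aldol cleavage and C3 is not touched.

Step 6
Reactants: 11 (+)-catechin
Product: 12 5,7,3′,4′-tetra-O-benzylcatechin
Conditions: BnBr, K2CO3, DMF, 0 °C → rt
Reagents that add atoms: benzyl bromide, BrCc1ccccc1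
Why: Williamson etherification under carbonate conditions alkylates the four phenols and leaves the aliphatic 3-OH and both stereocentres untouched.

Step 7
Reactants: 12 5,7,3′,4′-tetra-O-benzylcatechin
Product: 13 3,5,7,3′,4′-penta-O-benzylcatechin
Conditions: NaH, BnBr, Bu4NI (cat.), THF/DMF, 0 °C → rt
Reagents that add atoms: benzyl bromide, BrCc1ccccc1
Why: Williamson etherification of the secondary alcohol via its sodium alkoxide; with all phenols capped no base-induced ring opening is possible, so C2′ and C3′ keep their configuration.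

Step 8
Reactants: 10 (3R,4S)-3,5,7-tris(benzyloxy)-4-hydroxychroman-2-one; 13 penta-O-benzylcatechin
Product: 14 (3R,4R)-3,5,7-tris(benzyloxy)-4-(penta-O-benzylcatechin-8-yl)chroman-2-one
Conditions: TMSOTf (0.3 equiv), 13 (3 equiv), 4 Å MS, CH2Cl2, −78 → −40 °C; Et3N quench
Reagents that add atoms: none
Why: Acid-promoted Friedel–Crafts alkylation in which the C4 carbinol (silylated in situ) ionises to a benzylic cation stabilised by the 5- and 7-benzyloxy groups; the almost flat lactone ring exposes the face opposite the C3 benzyloxy group, so C8 of 13 should add 3,4-trans and set C4 as R, and the excess of 13 keeps self-alkylation of 10 down.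

Step 9
Reactants: 14 3,4-trans 4-aryl lactone
Product: 15 lactol (2-hydroxychroman, both anomers)
Conditions: DIBAL-H (1.2 equiv), CH2Cl2, −78 °C; Rochelle salt
Reagents that add atoms: none
Why: Partial reduction of a dihydrocoumarin by DIBAL-H stops at the aluminium hemiacetal at −78 °C and gives the lactol on work-up; the anomeric centre is lost again in step 10.

Step 10
Reactants: 15 lactol; 16 1-(benzyloxy)-4-bromobenzene
Product: 19 threo (1R,2R,3R) diol phenol, via aryl Grignard reagent 17 (not isolated), via open-chain aldehyde 18 (not isolated)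
Conditions: 16, Mg, THF, rt; Grignard solution (4 equiv) added to 15 and MgBr2·OEt2 in CH2Cl2, −78 → 0 °C; aq NH4Cl
Reagents that add atoms: none
Why: Grignard addition to a lactol, in which the first equivalent deprotonates 15 and releases aldehyde 18, magnesium bridges the carbonyl and the α-benzyloxy oxygen (Cram chelate), and the aryl group enters anti to the bulky diarylmethyl residue, setting C2 as R, threo to C3.

Step 11
Reactants: 19 threo diol phenol
Product: 20 threo (1R,2R,3S) alcohol aryl triflate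
Conditions: PhNTf2, Et3N, DMAP (cat.), CH2Cl2, 0 °C → rt
Reagents that add atoms: N-phenylbis(trifluoromethanesulfonimide), O=S(=O)(N(c1ccccc1)S(=O)(=O)C(F)(F)F)C(F)(F)F
Why: Phenol-selective triflation, since N-phenyltriflimide reacts with the phenoxide formed by Et3N but not with the hindered secondary benzylic alcohol, so only the oxygen on C8a is sulfonylated.

Step 12
Reactants: 20 threo alcohol aryl triflate
Product: 21 nona-O-benzylgambiriin C
Conditions: RockPhos Pd G3 (5 mol %), K3PO4, toluene, 80 °C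
Reagents that add atoms: none
Why: Pd(0) carrying the bulky biaryl phosphine inserts into the C8a–OTf bond, phosphate-assisted deprotonation places the C2 alkoxide on palladium, and C–O reductive elimination from the seven-membered oxapalladacycle releases the chroman. The closest known reaction is the Buchwald-type intramolecular etherification of ortho-(3-hydroxyalkyl)aryl halides and sulfonates with secondary alcohols, which gives 2-substituted chromans without loss of configuration at the carbinol carbon. Ring C (O1, C2, C3, C4, C4a, C8a) closes by 6-exo attack of the C2 oxygen on the aryl carbon C8a inside the palladium coordination sphere. No stereocentre is created: the C2–O bond and the C3 and C4 centres are untouched, so threo C2/C3 becomes 2,3-cis and C3/C4 stays trans. The step needs reductive elimination to outrun β-hydride elimination of the benzylic alkoxide and S–O cleavage of the triflate, which the hindered electron-rich ligand and the weak, poorly soluble base should secure; the five-membered alternative is excluded because O3 is benzylated, and the benzyloxy groups, being meta to C8a, do not deactivate it towards oxidative addition.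

Step 13
Reactants: 21 nona-O-benzylgambiriin C
Product: 22 gambiriin C
Conditions: H2 (1 atm), Pd(OH)2/C, THF/MeOH/H2O, rt
Reagents that add atoms: none
Why: Hydrogenolysis over Pearlman's catalyst should remove all nine benzyl ethers, while the benzylic C2–O1 bonds of both pyran rings and the C4–C8′ bond are not cleaved at 1 atm and room temperature.

**Compound list**

1 | 3,5-bis(benzyloxy)phenol | Oc1cc(OCc5ccccc5)cc(OCc5ccccc5)c1 | starting material
2 | 2,4-bis(benzyloxy)-6-hydroxybenzaldehyde | O=Cc1c(O)cc(OCc5ccccc5)cc1OCc5ccccc5 | intermediate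
3 | 2,4-bis(benzyloxy)-6-[(tert-butyldimethylsilyl)oxy]benzaldehyde | O=Cc1c(O[Si](C)(C)C(C)(C)C)cc(OCc5ccccc5)cc1OCc5ccccc5 | intermediate
4 | (R)-4-benzyloxazolidin-2-one | O=C1N[C@H](Cc5ccccc5)CO1 | starting material
5 | (benzyloxy)acetyl chloride | O=C(Cl)COCc5ccccc5 | starting material
6 | (R)-4-benzyl-3-[(benzyloxy)acetyl]oxazolidin-2-one | O=C(COCc5ccccc5)N1[C@H](Cc5ccccc5)COC1=O | intermediate
7 | dibutylboron (Z)-enolate of 6 (not isolated) | CCCCB(CCCC)O/C(=C\OCc5ccccc5)N1[C@H](Cc5ccccc5)COC1=O | intermediate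
8 | (R)-4-benzyl-3-[(2R,3S)-2-(benzyloxy)-3-{2,4-bis(benzyloxy)-6-[(tert-butyldimethylsilyl)oxy]phenyl}-3-hydroxypropanoyl]oxazolidin-2-one (syn aldol) | O=C([C@H](OCc5ccccc5)[C@@H](O)c2c(O[Si](C)(C)C(C)(C)C)cc(OCc5ccccc5)cc2OCc5ccccc5)N1[C@H](Cc5ccccc5)COC1=O | intermediate
9 | free phenol of 8 (not isolated) | O=C([C@H](OCc5ccccc5)[C@@H](O)c2c(O)cc(OCc5ccccc5)cc2OCc5ccccc5)N1[C@H](Cc5ccccc5)COC1=O | intermediate
10 | (3R,4S)-3,5,7-tris(benzyloxy)-4-hydroxychroman-2-one (3,4-trans) | O=C1Oc2cc(OCc5ccccc5)cc(OCc5ccccc5)c2[C@H](O)[C@H]1OCc5ccccc5 | intermediate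
11 | (+)-catechin, (2R,3S) | O[C@H]1Cc2c(O)cc(O)cc2O[C@@H]1c1ccc(O)c(O)c1 | starting material
12 | (2R,3S)-5,7-bis(benzyloxy)-2-[3,4-bis(benzyloxy)phenyl]chroman-3-ol | O[C@H]1Cc2c(OCc5ccccc5)cc(OCc5ccccc5)cc2O[C@@H]1c1ccc(OCc5ccccc5)c(OCc5ccccc5)c1 | intermediate
13 | (2R,3S)-3,5,7-tris(benzyloxy)-2-[3,4-bis(benzyloxy)phenyl]chromane (penta-O-benzylcatechin) | c5ccccc5CO[C@H]1Cc2c(OCc5ccccc5)cc(OCc5ccccc5)cc2O[C@@H]1c1ccc(OCc5ccccc5)c(OCc5ccccc5)c1 | intermediate
14 | (3R,4R)-3,5,7-tris(benzyloxy)-4-[(2R,3S)-penta-O-benzylcatechin-8-yl]chroman-2-one (3,4-trans) | O=C1Oc2cc(OCc5ccccc5)cc(OCc5ccccc5)c2[C@H](c6c(OCc5ccccc5)cc(OCc5ccccc5)c7c6O[C@H](c8ccc(OCc5ccccc5)c(OCc5ccccc5)c8)[C@@H](OCc5ccccc5)C7)[C@H]1OCc5ccccc5 | intermediate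
15 | lactol of 14 (2-hydroxychroman, anomeric mixture; C3 and C4 as in 14) | OC1Oc2cc(OCc5ccccc5)cc(OCc5ccccc5)c2[C@H](c6c(OCc5ccccc5)cc(OCc5ccccc5)c7c6O[C@H](c8ccc(OCc5ccccc5)c(OCc5ccccc5)c8)[C@@H](OCc5ccccc5)C7)[C@H]1OCc5ccccc5 | intermediate
16 | 1-(benzyloxy)-4-bromobenzene | Brc1ccc(OCc5ccccc5)cc1 | starting material
17 | [4-(benzyloxy)phenyl]magnesium bromide (not isolated) | Br[Mg]c1ccc(OCc5ccccc5)cc1 | intermediate
18 | ring-opened α-benzyloxy aldehyde of 15 as its bromomagnesium phenoxide (not isolated) | O=C[C@H](OCc5ccccc5)[C@@H](c6c(OCc5ccccc5)cc(OCc5ccccc5)c7c6O[C@H](c8ccc(OCc5ccccc5)c(OCc5ccccc5)c8)[C@@H](OCc5ccccc5)C7)c2c(O[Mg]Br)cc(OCc5ccccc5)cc2OCc5ccccc5 | intermediate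
19 | (1R,2R,3R)-2-(benzyloxy)-1-[4-(benzyloxy)phenyl]-3-[2,4-bis(benzyloxy)-6-hydroxyphenyl]-3-[(2R,3S)-penta-O-benzylcatechin-8-yl]propan-1-ol (C1/C2 threo; chain C1, C2, C3 = flavan C2, C3, C4) | c5ccccc5COc1ccc([C@@H](O)[C@H](OCc5ccccc5)[C@@H](c6c(OCc5ccccc5)cc(OCc5ccccc5)c7c6O[C@H](c8ccc(OCc5ccccc5)c(OCc5ccccc5)c8)[C@@H](OCc5ccccc5)C7)c2c(O)cc(OCc5ccccc5)cc2OCc5ccccc5)cc1 | intermediate
20 | aryl triflate of 19, (1R,2R,3S) (the C3 descriptor changes by CIP priority only) | c5ccccc5COc1ccc([C@@H](O)[C@H](OCc5ccccc5)[C@@H](c6c(OCc5ccccc5)cc(OCc5ccccc5)c7c6O[C@H](c8ccc(OCc5ccccc5)c(OCc5ccccc5)c8)[C@@H](OCc5ccccc5)C7)c2c(OS(=O)(=O)C(F)(F)F)cc(OCc5ccccc5)cc2OCc5ccccc5)cc1 | intermediate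
21 | nona-O-benzylgambiriin C: (2R,3R,4R)-3,5,7-tris(benzyloxy)-2-[4-(benzyloxy)phenyl]-4-[(2R,3S)-penta-O-benzylcatechin-8-yl]chromane | c5ccccc5COc1ccc([C@H]2Oc3cc(OCc5ccccc5)cc(OCc5ccccc5)c3[C@H](c6c(OCc5ccccc5)cc(OCc5ccccc5)c7c6O[C@H](c8ccc(OCc5ccccc5)c(OCc5ccccc5)c8)[C@@H](OCc5ccccc5)C7)[C@H]2OCc5ccccc5)cc1 | intermediate
22 | gambiriin C: (2R,3R,4R)-2-(4-hydroxyphenyl)-4-[(2R,3S)-catechin-8-yl]chromane-3,5,7-triol (2,3-cis, 3,4-trans) | Oc1ccc([C@H]2Oc3cc(O)cc(O)c3[C@H](c3c(O)cc(O)c4c3O[C@H](c3ccc(O)c(O)c3)[C@@H](O)C4)[C@H]2O)cc1 | target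

**Totals**
Total steps: 13. Longest linear sequence: 10 steps (1, 2, 4, 5, 8, 9, 10, 11, 12, 13).

**Three steps most likely to fail**

Step 12. β-Hydride elimination from the palladium alkoxide (giving aryl ketone and reduced arene) or S–O cleavage of the triflate may outrun C–O reductive elimination at the hindered arene. The fallback sets out from 20 and comes back at 21; it closes ring C from the other side, at O1–C2, with inversion. Oxidation of 20 with Dess–Martin periodinane gives the aryl ketone F1. Chelate-controlled reduction with Zn(BH4)2 in Et2O gives the erythro alcohol F2. Hydrolysis of the triflate with Et4NOH in dioxane gives the erythro phenol F3. Mitsunobu cyclisation (PPh3, DIAD, THF) then displaces the C2 hydroxyl by the phenol oxygen with inversion and gives 21.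

Step 8. Facial discrimination at the lactone cation may be insufficient, the cation may lose H-3 to give the coumarin, or 10 may alkylate itself. The fallback sets out from 10 and comes back at 21; the interflavan bond is made after ring closure, on a 2,3-cis flavan-4-yl cation, for which attack trans to the 3-oxygen is the established outcome. Methylation of 10 (MeI, Ag2O) gives the 4-methoxy lactone F4. DIBAL-H reduction gives the lactol F5. Addition of 17 under the conditions of step 10 gives the threo diol F6. Triflation as in step 11 gives the aryl triflate F7. Palladium-catalysed etherification as in step 12 gives the 4-methoxyflavan F8. F8 and 13 are then coupled with TMSOTf in CH2Cl2 at −78 °C to give 21.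

Step 10. Chelate control may be eroded, because the magnesium phenoxide set free on lactol opening and THF compete for magnesium, which would give an erythro/threo mixture at C2. The fallback sets out from 14 and comes back at 20; the phenol is capped before the addition. Aminolysis of 14 with Me(MeO)NH·HCl and AlMe3 gives the Weinreb amide F9. Triflation (PhNTf2, Et3N) gives its aryl triflate F10. DIBAL-H reduction at −78 °C gives the α-benzyloxy aldehyde F11. Addition of 17 to F11 with MgBr2·OEt2 in CH2Cl2 at −78 °C, now a plain Cram-chelate case, gives 20 directly.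

**Further compounds**
F1 | step 12 | aryl ketone from 20 (C1 carbonyl; C2 and C3 as in 20) | c5ccccc5COc1ccc(C(=O)[C@H](OCc5ccccc5)[C@@H](c6c(OCc5ccccc5)cc(OCc5ccccc5)c7c6O[C@H](c8ccc(OCc5ccccc5)c(OCc5ccccc5)c8)[C@@H](OCc5ccccc5)C7)c2c(OS(=O)(=O)C(F)(F)F)cc(OCc5ccccc5)cc2OCc5ccccc5)cc1
F2 | step 12 | erythro alcohol aryl triflate (C1 epimer of 20) | c5ccccc5COc1ccc([C@H](O)[C@H](OCc5ccccc5)[C@@H](c6c(OCc5ccccc5)cc(OCc5ccccc5)c7c6O[C@H](c8ccc(OCc5ccccc5)c(OCc5ccccc5)c8)[C@@H](OCc5ccccc5)C7)c2c(OS(=O)(=O)C(F)(F)F)cc(OCc5ccccc5)cc2OCc5ccccc5)cc1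
F3 | step 12 | erythro diol phenol (C1 epimer of 19) | c5ccccc5COc1ccc([C@H](O)[C@H](OCc5ccccc5)[C@@H](c6c(OCc5ccccc5)cc(OCc5ccccc5)c7c6O[C@H](c8ccc(OCc5ccccc5)c(OCc5ccccc5)c8)[C@@H](OCc5ccccc5)C7)c2c(O)cc(OCc5ccccc5)cc2OCc5ccccc5)cc1
F4 | step 8 | (3R,4S)-3,5,7-tris(benzyloxy)-4-methoxychroman-2-one (3,4-trans) | O=C1Oc2cc(OCc5ccccc5)cc(OCc5ccccc5)c2[C@H](OC)[C@H]1OCc5ccccc5
F5 | step 8 | lactol of F4 (anomeric mixture) | OC1Oc2cc(OCc5ccccc5)cc(OCc5ccccc5)c2[C@H](OC)[C@H]1OCc5ccccc5
F6 | step 8 | threo 2-(benzyloxy)-1-[4-(benzyloxy)phenyl]-3-[2,4-bis(benzyloxy)-6-hydroxyphenyl]-3-methoxypropan-1-ol (C2, C3 as in F4) | c5ccccc5COc1ccc([C@@H](O)[C@H](OCc5ccccc5)[C@@H](OC)c2c(O)cc(OCc5ccccc5)cc2OCc5ccccc5)cc1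
F7 | step 8 | aryl triflate of F6 | c5ccccc5COc1ccc([C@@H](O)[C@H](OCc5ccccc5)[C@@H](OC)c2c(OS(=O)(=O)C(F)(F)F)cc(OCc5ccccc5)cc2OCc5ccccc5)cc1
F8 | step 8 | 2,3-cis-3,4-trans-3,5,7-tris(benzyloxy)-2-[4-(benzyloxy)phenyl]-4-methoxychromane | c5ccccc5COc1ccc([C@H]2Oc3cc(OCc5ccccc5)cc(OCc5ccccc5)c3[C@H](OC)[C@H]2OCc5ccccc5)cc1
F9 | step 10 | Weinreb amide phenol from 14 (N-methoxy-N-methyl amide; C2 and C3 as in 19) | CON(C)C(=O)[C@H](OCc5ccccc5)[C@@H](c6c(OCc5ccccc5)cc(OCc5ccccc5)c7c6O[C@H](c8ccc(OCc5ccccc5)c(OCc5ccccc5)c8)[C@@H](OCc5ccccc5)C7)c2c(O)cc(OCc5ccccc5)cc2OCc5ccccc5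
F10 | step 10 | aryl triflate of F9 | CON(C)C(=O)[C@H](OCc5ccccc5)[C@@H](c6c(OCc5ccccc5)cc(OCc5ccccc5)c7c6O[C@H](c8ccc(OCc5ccccc5)c(OCc5ccccc5)c8)[C@@H](OCc5ccccc5)C7)c2c(OS(=O)(=O)C(F)(F)F)cc(OCc5ccccc5)cc2OCc5ccccc5
F11 | step 10 | α-benzyloxy aldehyde aryl triflate | O=C[C@H](OCc5ccccc5)[C@@H](c6c(OCc5ccccc5)cc(OCc5ccccc5)c7c6O[C@H](c8ccc(OCc5ccccc5)c(OCc5ccccc5)c8)[C@@H](OCc5ccccc5)C7)c2c(OS(=O)(=O)C(F)(F)F)cc(OCc5ccccc5)cc2OCc5ccccc5
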